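**Retrosynthetic overview**

1. Target 11 ⇒ tetraketide lactone 10, by opening the benzene ring (retro-Claisen) between the benzoyl-bearing carbon and the C–OH carbon that lies between the benzoyl- and the alkyl-bearing carbons. Then 10 ⇒ methyl benzoate 9 + β,δ-diketo lactone 8, by cutting the bond between the benzoyl C=O carbon and what is then the terminal CH3 carbon of the chain.
2. Enabling feature: the benzene ring carries oxygen on alternate carbons (a folded polyketide), and the side-chain carbinol oxygen stands 1,4 to that same C–OH ring carbon. This ring carbon, the alkyl-bearing ring carbon, the benzylic CH2, the carbinol CH and its oxygen are therefore the five atoms of a γ-butyrolactone. The lactone serves as the ester of the Claisen closure, its opening frees the (R)-alcohol without a protecting group, and the substituent on the lactone α-carbon shuts off the competing aldol fold.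
3. 8 ⇒ lactone 6 by two C-acetylations; 6 ⇒ keto lactone 5 (methylenation) ⇒ acid chloride 2 + Grignard reagent 4. The stereocentre comes from commercial (R)-5-oxotetrahydrofuran-2-carboxylic acid 1.
4. Ring order: the γ-lactone (temporary ring) is present from the start; the benzene ring is built last, from the open chain, in the same operation that opens the lactone.

Key step: step 6

Remark: 7, 8 and 10 are drawn as keto forms but should exist as enol/C3-epimer mixtures, which does not matter because C3 ends as an aromatic carbon; 1, 3 and 9 are taken as commercial.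

**Route**

Step 1
Reactants: 1 (R)-5-oxotetrahydrofuran-2-carboxylic acid
Product: 2 (R)-5-oxotetrahydrofuran-2-carbonyl chloride
Conditions: (COCl)2, DMF (cat.), CH2Cl2, 0 °C → rt
Reagents that add atoms: oxalyl chloride, ClC(=O)C(=O)Cl
Why: Acid chloride formation through the Vilsmeier-type chloroiminium species is neutral and fast, so the lactone and the oxygen-bearing stereocentre should not be affected.

Step 2
Reactants: 2 (R)-5-oxotetrahydrofuran-2-carbonyl chloride; 3 5-bromo-2-methylpent-2-ene
Product: 5 (R)-5-(5-methylhex-4-enoyl)dihydrofuran-2(3H)-one, via Grignard reagent 4 (not isolated)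
Conditions: 3, Mg, THF, rt; then 2, Fe(acac)3 (3 mol %), THF, −78 °C
Reagents that add atoms: none
Why: Iron-catalysed cross-coupling of a Grignard reagent with an acid chloride (ketone synthesis) should outrun addition to the lactone and to the product ketone at −78 °C, and the stereocentre is carried over unchanged from 2.

Step 3
Reactants: 5 (R)-5-(5-methylhex-4-enoyl)dihydrofuran-2(3H)-one
Product: 6 (R)-5-(6-methylhepta-1,5-dien-2-yl)dihydrofuran-2(3H)-one
Conditions: Zn, CH2Br2, TiCl4, THF/CH2Cl2, 0 °C → rt
Reagents that add atoms: dibromomethane, BrCBr
Why: The Lombardo methylenation is non-basic and selective for ketones over lactones, so the 1,1-disubstituted alkene should form without epimerising the adjacent stereocentre, which from here on has no neighbouring carbonyl group and can no longer epimerise.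

Step 4
Reactants: 6 (R)-5-(6-methylhepta-1,5-dien-2-yl)dihydrofuran-2(3H)-one
Product: 7 (5R)-3-acetyl-5-(6-methylhepta-1,5-dien-2-yl)dihydrofuran-2(3H)-one
Conditions: LiN(iPr)2 (1.05 equiv), THF, −78 °C; MeC(O)N(OMe)Me, −78 → 0 °C; cold 1 M HCl
Reagents that add atoms: N-methoxy-N-methylacetamide, CC(=O)N(C)OC
Why: Crossed Claisen-type C-acylation of the lactone lithium enolate with a Weinreb amide, whose chelated tetrahedral adduct should hold until work-up and so prevent double acylation; the new C3 centre needs no control.

Step 5
Reactants: 7 (5R)-3-acetyl-5-(6-methylhepta-1,5-dien-2-yl)dihydrofuran-2(3H)-one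
Product: 8 (5R)-5-(6-methylhepta-1,5-dien-2-yl)-3-(3-oxobutanoyl)dihydrofuran-2(3H)-one
Conditions: LiN(iPr)2 (2.2 equiv), THF, −78 → 0 °C; MeC(O)N(OMe)Me, −78 → 0 °C; cold 1 M HCl
Reagents that add atoms: N-methoxy-N-methylacetamide, CC(=O)N(C)OC
Why: γ-Acylation of a β-keto ester dianion (here a β-keto lactone), in which the second, less stabilised carbanion at the acetyl CH3 is the reactive site and the Weinreb amide stops at the ketone stage.

Step 6
Reactants: 8 (5R)-5-(6-methylhepta-1,5-dien-2-yl)-3-(3-oxobutanoyl)dihydrofuran-2(3H)-one; 9 methyl benzoate
Product: 11 (R)-[2,4,6-trihydroxy-3-(2-hydroxy-7-methyl-3-methylideneoct-6-en-1-yl)phenyl](phenyl)methanone, via tetraketide lactone 10 (not isolated)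
Conditions: LiN(iPr)2 (4.2 equiv), THF, −78 → 0 °C; 9, 0 °C → rt; then Mg(OMe)2, MeOH, 65 °C, same flask, under argon; cold 1 M HCl to pH 4
Reagents that add atoms: none
Why: Proposed new method: LiN(iPr)2 should convert 8 into its trianion (lactone C3, the central CH2 and the terminal CH3 of the 3-oxobutanoyl chain), whose least stabilised terminal carbanion attacks the ester carbonyl of 9 and expels methoxide, which forms the benzoyl C–C bond and gives the polyenolate of tetraketide 10. Methanolic Mg(OMe)2 then sets up the chelated enolate equilibrium in which the new doubly activated carbon (between the benzoyl and the neighbouring keto group) attacks the lactone carbonyl (or the methyl ester formed from it by methanolysis, which leads to the same product), the carbinol oxygen leaves as the alkoxide, and triple enolisation gives the benzene ring. The closest known reaction types are the terminal C-acylation of β,δ-diketo ester trianions with aromatic esters and the Claisen-type cyclisation of 3,5,7-triketo esters or their 2-pyranone forms to acylphloroglucinols by Mg(OMe)2; new here are the γ-lactone as acyl acceptor and the one-flask sequence. The benzene ring closes by a 6-(enolendo)-exo-trig attack on the lactone C=O; no stereocentre is formed, and the (R)-carbinol centre is kept because neither its C–O nor its C–H bond is touched. The step needs terminal over internal C-acylation, which the reactivity order of the trianion sites secures, and the Claisen fold over the aldol fold onto the benzoyl ketone, which the side-chain substituent on the lactone α-carbon secures, since an aldol product there would hold a quaternary carbon, could not aromatise and would revert.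

**Compound list**

1 | (R)-5-oxotetrahydrofuran-2-carboxylic acid | OC(=O)[C@H]1CCC(=O)O1 | starting material
2 | (R)-5-oxotetrahydrofuran-2-carbonyl chloride | ClC(=O)[C@H]1CCC(=O)O1 | intermediate
3 | 5-bromo-2-methylpent-2-ene | CC(C)=CCCBr | starting material
4 | (4-methylpent-3-en-1-yl)magnesium bromide | CC(C)=CCC[Mg]Br | intermediate (not isolated)
5 | (R)-5-(5-methylhex-4-enoyl)dihydrofuran-2(3H)-one | CC(C)=CCCC(=O)[C@H]1CCC(=O)O1 | intermediate
6 | (R)-5-(6-methylhepta-1,5-dien-2-yl)dihydrofuran-2(3H)-one | C=C(CCC=C(C)C)[C@H]1CCC(=O)O1 | intermediate
7 | (5R)-3-acetyl-5-(6-methylhepta-1,5-dien-2-yl)dihydrofuran-2(3H)-one (C3 epimers/enol) | C=C(CCC=C(C)C)[C@H]1CC(C(C)=O)C(=O)O1 | intermediate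
8 | (5R)-5-(6-methylhepta-1,5-dien-2-yl)-3-(3-oxobutanoyl)dihydrofuran-2(3H)-one (C3 epimers/enols) | C=C(CCC=C(C)C)[C@H]1CC(C(=O)CC(C)=O)C(=O)O1 | intermediate
9 | methyl benzoate | COC(=O)c1ccccc1 | starting material
10 | (5R)-3-(3,5-dioxo-5-phenylpentanoyl)-5-(6-methylhepta-1,5-dien-2-yl)dihydrofuran-2(3H)-one (as its polyenolate) | C=C(CCC=C(C)C)[C@H]1CC(C(=O)CC(=O)CC(=O)c2ccccc2)C(=O)O1 | intermediate (not isolated)
11 | (R)-[2,4,6-trihydroxy-3-(2-hydroxy-7-methyl-3-methylideneoct-6-en-1-yl)phenyl](phenyl)methanone | C=C(CCC=C(C)C)[C@H](O)Cc1c(O)cc(O)c(C(=O)c2ccccc2)c1O | target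

**Step count and risks**

Total step count: 6. Longest linear sequence: 6 steps (1 → 11); the Grignard reagent is made within step 2.

Steps most likely to fail:

1. Step 6 (Proposed new method). The benzoylation may stop short through proton transfer from the freshly acylated chain to unreacted trianion. Methoxide may cleave the polyketone chain (retro-Claisen) before the ring closes. O-cyclisation to a pyranone may stall under the one-flask conditions. The fallback uses known chemistry and goes stepwise through isolated 2-pyranones. It sets out from 8: DBU in toluene at 80 °C should move the acyl group from the side-chain oxygen to the enol oxygen (the known cyclisation of β,δ-diketo esters to 4-hydroxy-2-pyranones) and give 4-hydroxy-3-[(2R)-2-hydroxy-7-methyl-3-methylideneoct-6-en-1-yl]-6-methyl-2H-pyran-2-one F1. Its trianion (alkoxide, pyranone oxide and 6-CH2 carbanion; LiN(iPr)2, 3.3 equiv, THF, −78 → 0 °C) is then C-benzoylated at the 6-methyl group with 9, which should give 4-hydroxy-3-[(2R)-2-hydroxy-7-methyl-3-methylideneoct-6-en-1-yl]-6-(2-oxo-2-phenylethyl)-2H-pyran-2-one F2, purified at this stage. Mg(OMe)2 in MeOH at reflux then opens the pyranone and closes the benzene ring by the known Claisen recyclisation of 6-(2-oxoalkyl)-4-hydroxy-2-pyranones, which comes back to the route at 11.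

2. Step 5. The dianion may be quenched by proton exchange with the α-protons of the amide, and addition to the amide carbonyl may be slow, so that 7 is returned. The fallback replaces acylation by aldol addition and oxidation. It sets out from 7: the same dianion (LiN(iPr)2, 2.2 equiv, THF, −78 °C) is treated with acetaldehyde, a far better electrophile, which should give (5R)-3-(3-hydroxybutanoyl)-5-(6-methylhepta-1,5-dien-2-yl)dihydrofuran-2(3H)-one F3 as a diastereomer mixture. Oxidation of the β-hydroxy ketone with Dess–Martin periodinane (CH2Cl2, 0 °C → rt) comes back to the route at 8.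

3. Step 3. Methylenation at the hindered, chelating α-acyloxy ketone may be slow, with competing enolisation (erosion of configuration at the adjacent centre) or reductive side reactions of the titanium reagent. The fallback is a two-stage Peterson olefination. It sets out from 5: Me3SiCH2MgCl/CeCl3 (THF, −78 °C), a non-basic nucleophile that adds rather than enolises, should give (5R)-5-[2-hydroxy-6-methyl-1-(trimethylsilyl)hept-5-en-2-yl]dihydrofuran-2(3H)-one F4 as a mixture of carbinol epimers. Acid-promoted elimination (p-TsOH cat., CH2Cl2, 0 °C) then comes back to the route at 6.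

**Further compounds**

F1 | step 6 | 4-hydroxy-3-[(2R)-2-hydroxy-7-methyl-3-methylideneoct-6-en-1-yl]-6-methyl-2H-pyran-2-one | C=C(CCC=C(C)C)[C@H](O)CC1=C(O)C=C(C)OC1=O
F2 | step 6 | 4-hydroxy-3-[(2R)-2-hydroxy-7-methyl-3-methylideneoct-6-en-1-yl]-6-(2-oxo-2-phenylethyl)-2H-pyran-2-one | C=C(CCC=C(C)C)[C@H](O)CC1=C(O)C=C(CC(=O)c2ccccc2)OC1=O
F3 | step 5 | (5R)-3-(3-hydroxybutanoyl)-5-(6-methylhepta-1,5-dien-2-yl)dihydrofuran-2(3H)-one | C=C(CCC=C(C)C)[C@H]1CC(C(=O)CC(C)O)C(=O)O1
F4 | step 3 | (5R)-5-[2-hydroxy-6-methyl-1-(trimethylsilyl)hept-5-en-2-yl]dihydrofuran-2(3H)-one | CC(C)=CCCC(O)(C[Si](C)(C)C)[C@H]1CCC(=O)O1
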